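The numbers in the tables are simulated with made-up constants, noise included.

The chemist who has to rank alpha, delta, beta and theta wants a rule of thumb from the earlier runs first.

| flask | first end groups | second end groups | temperature | remark | time |
|---|---|---|---|---|---|
| red | 0.050 M | 0.55 equiv (in portions, 2) | −2 °C | run made earlier; portions every 1.5 min |  |
| ochre | 0.050 M | 0.83 equiv (in portions, 2) | 14 °C | run made earlier; portions every 1.5 min |  |
| grey | 0.025 M | 1.1 equiv (in portions, 2) | −2 °C | run made earlier; portions every 1.5 min |  |
| delta | 0.050 M | 1.10 equiv (in portions, 2) | −10 °C | the portions of second end groups follow each other after 1.5 min, the first at the start | 3.0 min |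
| theta | 0.050 M | 1.10 equiv (in portions, 2) | 20 °C | the portions of second end groups follow each other after 0.40 min, the first at the start | 3.0 min |
| alpha | 0.050 M | 1.10 equiv (in portions, 2) | −10 °C | the portions of second end groups follow each other after 0.40 min, the first at the start | 3.0 min |
| beta | 0.050 M | 1.10 equiv (in portions, 2) | 20 °C | the portions of second end groups follow each other after 1.5 min, the first at the start | 3.0 min |

| run | time / min | links / % |
|---|---|---|
| red | 1.33 | 5.1 |
| red | 3.00 | 10.2 |
| red | 4.00 | 9.5 |
| red | 6.00 | 9.9 |
| red | 8.00 | 9.5 |
| red | 12.0 | 7.5 |
| ochre | 0.250 | 8.4 |
| ochre | 0.417 | 8.3 |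
| ochre | 0.667 | 7.0 |
| ochre | 1.00 | 6.9 |
| ochre | 1.50 | 4.7 |
| ochre | 2.50 | 11.6 |
| ochre | 4.00 | 7.5 |
| grey | 2.00 | 15.1 |
| grey | 4.00 | 18.3 |
| grey | 6.00 | 18.1 |
| grey | 8.00 | 16.2 |
| grey | 12.0 | 13.5 |

(scatter of a reading: 0.5 percentage points)

- what was read earlier has a scatter of 0.5 percentage points, one standard deviation

- ranking by amount of links, in percent of the first end groups charged, from high to low, at 3.0 min (delta / theta / alpha / beta)
- the amount of links, in percent of the first end groups charged of the flask you put first, at 3.0 min
- the amount of links, in percent of the first end groups charged of the flask you put last, at 3.0 min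

We would begin with links per second end group charged. In the red run at 3.00 min, with both portions in, links stand at 10.2% on 0.55 equiv, which gives 0.185. The grey run at 4.00 min gives 0.166. Applied honestly to 1.10 equiv, the rule gives 20.4% for the cold flasks, alpha and delta, before any loss. The ochre run at 14 °C falls from 8.4% to 4.7% between 0.250 min and 1.50 min, so we put the warm flasks, beta and theta, lower.

But the rule has a border. Take the portion strength, the concentration of second end groups that one portion adds: c(first end groups) times equivalents, divided by the number of portions. Red and grey share one strength, 0.0138 M and 0.0138 M, so both readings of links per second end group charged belong to that one strength. Ochre reaches 0.0208 M, at another temperature. The four new flasks stand at 0.0275 M, twice the red strength and above every earlier run. Our 20.4% therefore rests on a portion strength beyond those of the earlier runs.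

The forecast gave alpha > delta > beta > theta, with 18.5% first and 4% last, reasoning that links “form quickly from each portion”; its top lies below our figure.

The flasks give alpha > delta > beta > theta, with 42.6% and 5.52%. Alpha holds 0.387 links per second end group charged, twice the red reading, and the links' half-life by over-reaction alone in alpha, 56 min, is long against 3.0 min.

    first end groups + second end groups → links (k = 2.50 /M/s, Ea = 57.0 kJ/mol)
    first end groups + second end groups → rings, rate k2*[first end groups] as long as [second end groups] is above zero (k = 0.0840 /s, Ea = 69.0 kJ/mol)
    second end groups → decomposition product (k = 7.60 × 10⁻⁶ /s, Ea = 91.0 kJ/mol)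
    links → over-reaction product (k = 0.00870 /s, Ea = 80.0 kJ/mol)
    second end groups → decomposed reagent (k = 0.0550 /s, Ea = 87.0 kJ/mol)
    (constants at 20 °C)

A neighbour of theta, at theta's 20 °C but charged with 0.280 equiv, has a portion strength of 0.00700 M, half the red one, and at 3.00 min this neighbour holds 0.569% links, or 0.0203 per second end group charged.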